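**Plan**

- The target is read as the all-cis (2R,3R,4R)-oxolane. Its C3 carries a one-carbon branch (C3–CH2OH) flanked by C2 (aryl) and C4 (benzyl). This is the pattern left when a 2-aryl-5-benzyl-3,4-epoxyoxane pushes one oxirane carbon out of the ring as CHO.
- Retrosynthesis: CH2OH goes back to CHO; the C2–C3 ring bond of the oxolane is cut (reverse 1,2-shift) to the epoxyoxane; the oxirane goes back to the ring alkene of a dihydropyran. The dihydropyran is cut at C=C (metathesis), at O–CH(aryl) (allylic etherification) and at CH–CH2Ar (imide alkylation).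
- Forward: a cinnamyl carbonate and a 2-benzylbut-3-en-1-ol are joined at the benzylic C–O bond, the six-membered ring closes by metathesis, the oxirane is fused on, the oxane contracts to the oxolane, and reduction ends the route.
- Stereochemistry: the benzyl-bearing centre comes from an oxazolidinone alkylation, the aryl-bearing centre from the iridium/phosphoramidite catalyst, and the oxirane face from the two cis substituents. C3 comes from a bromide-relayed shift that inverts the receiving carbon twice, which is why the oxirane oxygen is placed trans to aryl and benzyl.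

Key step: step 12

Remark: the (Ra,Rc,Rc) phosphoramidite named in step 9 is assumed to give the R branched ether, as with other O- and N-nucleophiles on E-cinnamyl carbonates; if a model run showed the opposite sense, the mirror-image ligand would be used with nothing else changed.

Oxane numbering used below: O1, C2 (aryl), C3 and C4 (oxirane carbons), C5 (benzyl), C6.

**Route**

Step 1
Reactants: 1 (E)-3,4,5-trimethoxycinnamic acid
Product: 2 methyl (E)-3-(3,4,5-trimethoxyphenyl)prop-2-enoate
Conditions: MeOH, H2SO4 (cat.), reflux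
Reagents that add atoms: methanol, CO
Why: Fischer esterification, to which the E alkene and the aryl methyl ethers are inert.

Step 2
Reactants: 2 methyl (E)-3-(3,4,5-trimethoxyphenyl)prop-2-enoate
Product: 3 (E)-3-(3,4,5-trimethoxyphenyl)prop-2-en-1-ol
Conditions: iBu2AlH (2.2 equiv), CH2Cl2, −78 °C; aq. KNaC4H4O6 (potassium sodium tartrate)
Reagents that add atoms: none
Why: 1,2-reduction of the unsaturated ester by iBu2AlH at low temperature should give the E allylic alcohol without touching the alkene.

Step 3
Reactants: 3 (E)-3-(3,4,5-trimethoxyphenyl)prop-2-en-1-ol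
Product: 4 tert-butyl (E)-3-(3,4,5-trimethoxyphenyl)prop-2-en-1-yl carbonate
Conditions: Boc2O, Bu4NHSO4 (cat.), 30% aq. NaOH, CH2Cl2, 0 °C to rt
Reagents that add atoms: di-tert-butyl dicarbonate, CC(C)(C)OC(=O)OC(=O)OC(C)(C)C
Why: phase-transfer O-acylation of the primary allylic alcohol gives the carbonate whose tert-butoxide by-product will not compete as a nucleophile in step 9.

Step 4
Reactants: 5 2,4,5-trimethoxybenzaldehyde
Product: 6 (2,4,5-trimethoxyphenyl)methanol
Conditions: NaBH4, MeOH, 0 °C
Reagents that add atoms: none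
Why: borohydride reduction of an aryl aldehyde.

Step 5
Reactants: 6 (2,4,5-trimethoxyphenyl)methanol
Product: 7 1-(bromomethyl)-2,4,5-trimethoxybenzene
Conditions: PBr3 (0.4 equiv), Et2O, 0 °C; cold filtration, used at once
Reagents that add atoms: phosphorus tribromide, BrP(Br)Br
Why: bromodehydroxylation of the benzylic alcohol through its phosphite ester; the electron-rich bromide is labile and is therefore taken on immediately.

Step 6
Reactants: 8 but-3-enoic acid; 9 (R)-4-benzyl-1,3-oxazolidin-2-one
Product: 11 (4R)-4-benzyl-3-(but-3-enoyl)-1,3-oxazolidin-2-one, via but-3-enoic pivalic anhydride 10 (not isolated)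
Conditions: t-BuCOCl, Et3N, THF, −20 °C; then LiCl, 9, −20 °C to rt
Reagents that add atoms: none
Why: N-acylation through the mixed pivalic anhydride, which is attacked at its unhindered butenoyl carbonyl; any drift of the double bond into conjugation is harmless because both imides give the same dienolate in step 7.

Step 7
Reactants: 11 (4R)-4-benzyl-3-(but-3-enoyl)-1,3-oxazolidin-2-one; 7 1-(bromomethyl)-2,4,5-trimethoxybenzene
Product: 13 (4R)-4-benzyl-3-{(2R)-2-[(2,4,5-trimethoxyphenyl)methyl]but-3-enoyl}-1,3-oxazolidin-2-one, via sodium dienolate 12 (not isolated)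
Conditions: NaN(SiMe3)2 (1.05 equiv), THF, −78 °C; then 7, −78 to −40 °C; AcOH quench at −78 °C
Reagents that add atoms: none
Why: Evans alkylation of the chelated Z sodium dienolate, which should react at its α-carbon with the benzylic bromide on the face away from the auxiliary benzyl group and so set the R centre that becomes C4 of the target.

Step 8
Reactants: 13 (4R)-4-benzyl-3-{(2R)-2-[(2,4,5-trimethoxyphenyl)methyl]but-3-enoyl}-1,3-oxazolidin-2-one
Product: 14 (2R)-2-[(2,4,5-trimethoxyphenyl)methyl]but-3-en-1-ol
Conditions: LiBH4, MeOH (1 equiv), Et2O, 0 °C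
Reagents that add atoms: none
Why: reductive cleavage of the N-acyl oxazolidinone to the primary alcohol, which releases the auxiliary and should not epimerise the α-centre at this temperature.

Step 9
Reactants: 14 (2R)-2-[(2,4,5-trimethoxyphenyl)methyl]but-3-en-1-ol; 4 tert-butyl (E)-3-(3,4,5-trimethoxyphenyl)prop-2-en-1-yl carbonate
Product: 17 1,2,3-trimethoxy-5-[(1R)-1-({(2R)-2-[(2,4,5-trimethoxyphenyl)methyl]but-3-en-1-yl}oxy)prop-2-en-1-yl]benzene, via lithium alkoxide 15 (not isolated), via copper alkoxide 16 (not isolated)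
Conditions: 14, n-BuLi, THF, 0 °C; CuI (1 equiv), rt; then 4 (1.3 equiv), [Ir(cod)Cl]2 (2 mol %), (Ra,Rc,Rc)-O,O'-(1,1'-binaphthyl-2,2'-diyl) N,N-bis(1-phenylethyl)phosphoramidite (4 mol %), THF, rt
Reagents that add atoms: none
Why: iridium-catalysed branched-selective asymmetric allylic etherification, in which the monovalent copper alkoxide attacks the aryl-substituted terminus of the allyl-iridium intermediate and the phosphoramidite alone fixes the new benzylic C–O centre as R, the remote centre of the alkoxide having little say.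

Step 10
Reactants: 17 1,2,3-trimethoxy-5-[(1R)-1-({(2R)-2-[(2,4,5-trimethoxyphenyl)methyl]but-3-en-1-yl}oxy)prop-2-en-1-yl]benzene
Product: 18 (3R,6R)-6-(3,4,5-trimethoxyphenyl)-3-[(2,4,5-trimethoxyphenyl)methyl]-3,6-dihydro-2H-pyran
Conditions: (H2IMes)(PCy3)Cl2Ru=CHPh (second-generation Grubbs catalyst, 3 mol %), CH2Cl2, 40 °C
Reagents that add atoms: none
Why: ring-closing metathesis of the two vinyl groups closes the six-membered ring with loss of ethylene and leaves both stereocentres untouched, so aryl and benzyl end up cis.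

Step 11
Reactants: 18 (3R,6R)-6-(3,4,5-trimethoxyphenyl)-3-[(2,4,5-trimethoxyphenyl)methyl]-3,6-dihydro-2H-pyran
Product: 19 (1R,2S,5S,6R)-2-(3,4,5-trimethoxyphenyl)-5-[(2,4,5-trimethoxyphenyl)methyl]-3,7-dioxabicyclo[4.1.0]heptane
Conditions: mCPBA (1.2 equiv), NaHCO3, CH2Cl2, 0 °C
Reagents that add atoms: 3-chloroperoxybenzoic acid, OOC(=O)c1cccc(Cl)c1
Why: Prilezhaev epoxidation, in which the peracid should reach the ring alkene from the face opposite to the two cis substituents (one of them is pseudoaxial in either half-chair), giving the oxirane trans to aryl and benzyl.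

Step 12
Reactants: 19 (1R,2S,5S,6R)-2-(3,4,5-trimethoxyphenyl)-5-[(2,4,5-trimethoxyphenyl)methyl]-3,7-dioxabicyclo[4.1.0]heptane
Product: 21 (2R,3S,4R)-2-(3,4,5-trimethoxyphenyl)-4-[(2,4,5-trimethoxyphenyl)methyl]oxolane-3-carbaldehyde, via lithium trans-bromohydrinate 20 (not isolated)
Conditions: LiBr (anhydrous, 1.5 equiv), tetramethylurea (1.5 equiv), toluene, 80 °C; cooled to 0 °C, pH 7 buffer, crude aldehyde used at once
Reagents that add atoms: none
Why: Li+ activates the oxirane and bromide opens it from the face opposite to oxygen, with inversion at C4 (the carbon remote from the ring oxygen), to the bromohydrinate 20; in its chair with O– and Br equatorial the ring bond C2–C3 is antiperiplanar to C4–Br, and C2 migrates from C3 to C4 with a second inversion there and retention in C2, while C3 becomes the formyl carbon and LiBr is returned. The closest known reaction type is the lithium halide promoted Meinwald (semipinacol) ring contraction of cyclohexene oxides to cyclopentanecarbaldehydes and of epoxypyranosides to C-formyl furanosides. The oxolane ring is not closed by a cyclisation but by contraction of the oxane through this suprafacial 1,2-shift, its new C2–C3 bond forming by intramolecular backside displacement of bromide. The new stereocentre (C3 of the oxolane, former C4 of the oxane) is set by the two successive inversions, so the new ring bond ends on the face the oxirane oxygen had occupied and the formyl group comes out cis to both aryl and benzyl, while C2 and C4 of the oxolane are carried over unchanged. The step needs ring-bond migration rather than hydride shift to an oxanone, and the diequatorial bromohydrinate secures this because only the ring bond, never the carbinol hydrogen, lies anti to C–Br, the migrating carbon being further helped by its oxygen and aryl substituents. The site of bromide attack is not critical, since opening at C3 followed by migration of C5 would lead to the same aldehyde with the same configuration.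

Step 13
Reactants: 21 (2R,3S,4R)-2-(3,4,5-trimethoxyphenyl)-4-[(2,4,5-trimethoxyphenyl)methyl]oxolane-3-carbaldehyde
Product: 22 [(2R,3R,4R)-2-(3,4,5-trimethoxyphenyl)-4-[(2,4,5-trimethoxyphenyl)methyl]oxolan-3-yl]methanol
Conditions: NaBH4 (excess), MeOH/THF, −20 °C, aldehyde added to the hydride
Reagents that add atoms: none
Why: borohydride reduction of the aldehyde is fast at low temperature and should fix the epimerisable C3 centre as the primary alcohol before enolisation can occur.

**Compound list**

1 | (E)-3,4,5-trimethoxycinnamic acid | COc1cc(/C=C/C(=O)O)cc(OC)c1OC | starting material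
2 | methyl (E)-3-(3,4,5-trimethoxyphenyl)prop-2-enoate | COC(=O)/C=C/c1cc(OC)c(OC)c(OC)c1 | intermediate
3 | (E)-3-(3,4,5-trimethoxyphenyl)prop-2-en-1-ol | OC/C=C/c1cc(OC)c(OC)c(OC)c1 | intermediate
4 | tert-butyl (E)-3-(3,4,5-trimethoxyphenyl)prop-2-en-1-yl carbonate | CC(C)(C)OC(=O)OC/C=C/c1cc(OC)c(OC)c(OC)c1 | intermediate
5 | 2,4,5-trimethoxybenzaldehyde | COc1cc(OC)c(OC)cc1C=O | starting material
6 | (2,4,5-trimethoxyphenyl)methanol | COc1cc(OC)c(OC)cc1CO | intermediate
7 | 1-(bromomethyl)-2,4,5-trimethoxybenzene | COc1cc(OC)c(OC)cc1CBr | intermediate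
8 | but-3-enoic acid | C=CCC(=O)O | starting material
9 | (R)-4-benzyl-1,3-oxazolidin-2-one | O=C1OC[C@@H](Cc2ccccc2)N1 | starting material
10 | but-3-enoic pivalic anhydride | C=CCC(=O)OC(=O)C(C)(C)C | intermediate
11 | (4R)-4-benzyl-3-(but-3-enoyl)-1,3-oxazolidin-2-one | C=CCC(=O)N1C(=O)OC[C@H]1Cc1ccccc1 | intermediate
12 | sodium Z-dienolate of 11 | [Na+].[O-]/C(=C\C=C)N1C(=O)OC[C@H]1Cc1ccccc1 | intermediate
13 | (4R)-4-benzyl-3-{(2R)-2-[(2,4,5-trimethoxyphenyl)methyl]but-3-enoyl}-1,3-oxazolidin-2-one | COc1cc(OC)c(OC)cc1C[C@H](C=C)C(=O)N1C(=O)OC[C@H]1Cc1ccccc1 | intermediate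
14 | (2R)-2-[(2,4,5-trimethoxyphenyl)methyl]but-3-en-1-ol | COc1cc(OC)c(OC)cc1C[C@H](C=C)CO | intermediate
15 | lithium (2R)-2-[(2,4,5-trimethoxyphenyl)methyl]but-3-en-1-olate | COc1cc(OC)c(OC)cc1C[C@H](C=C)C[O-].[Li+] | intermediate
16 | copper (2R)-2-[(2,4,5-trimethoxyphenyl)methyl]but-3-en-1-olate (monovalent copper) | COc1cc(OC)c(OC)cc1C[C@H](C=C)C[O-].[Cu+] | intermediate
17 | 1,2,3-trimethoxy-5-[(1R)-1-({(2R)-2-[(2,4,5-trimethoxyphenyl)methyl]but-3-en-1-yl}oxy)prop-2-en-1-yl]benzene | COc1cc(OC)c(OC)cc1C[C@H](C=C)CO[C@@H](c1cc(OC)c(OC)c(OC)c1)C=C | intermediate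
18 | (3R,6R)-6-(3,4,5-trimethoxyphenyl)-3-[(2,4,5-trimethoxyphenyl)methyl]-3,6-dihydro-2H-pyran (aryl and benzyl cis) | COc1cc(OC)c(OC)cc1C[C@H]1CO[C@@H](c2cc(OC)c(OC)c(OC)c2)C=C1 | intermediate
19 | (1R,2S,5S,6R)-2-(3,4,5-trimethoxyphenyl)-5-[(2,4,5-trimethoxyphenyl)methyl]-3,7-dioxabicyclo[4.1.0]heptane (3,4-epoxyoxane; oxirane oxygen trans to the cis aryl and benzyl groups) | COc1cc(OC)c(OC)cc1C[C@H]1CO[C@@H](c2cc(OC)c(OC)c(OC)c2)[C@@H]2O[C@H]12 | intermediate
20 | lithium (2S,3S,4S,5S)-4-bromo-2-(3,4,5-trimethoxyphenyl)-5-[(2,4,5-trimethoxyphenyl)methyl]oxan-3-olate (Br cis to aryl and benzyl, O trans to them) | COc1cc(OC)c(OC)cc1C[C@H]1CO[C@@H](c2cc(OC)c(OC)c(OC)c2)[C@H]([O-])[C@H]1Br.[Li+] | intermediate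
21 | (2R,3S,4R)-2-(3,4,5-trimethoxyphenyl)-4-[(2,4,5-trimethoxyphenyl)methyl]oxolane-3-carbaldehyde (all-cis) | COc1cc(OC)c(OC)cc1C[C@H]1CO[C@@H](c2cc(OC)c(OC)c(OC)c2)[C@H]1C=O | intermediate
22 | [(2R,3R,4R)-2-(3,4,5-trimethoxyphenyl)-4-[(2,4,5-trimethoxyphenyl)methyl]oxolan-3-yl]methanol (all-cis) | COc1cc(OC)c(OC)cc1C[C@H]1CO[C@@H](c2cc(OC)c(OC)c(OC)c2)[C@H]1CO | target

**Count**

Total steps: 13. Longest linear sequence: 9 steps (steps 4, 5, 7, 8, 9, 10, 11, 12, 13, starting from 5).

**Steps most likely to fail**

Step 12. Two things may go wrong: bromide may attack the oxirane only slowly, because it has to approach from the face that carries aryl and benzyl, and the all-cis aldehyde may enolise and epimerise at C3 at 80 °C in the presence of the lithium salt. The fallback separates opening from migration and runs the shift cold. It sets out from 19, which is opened with LiI/AcOH in THF at −20 °C to the isolable trans-iodohydrin (2S,3S,4S,5S)-4-iodo-2-(3,4,5-trimethoxyphenyl)-5-[(2,4,5-trimethoxyphenyl)methyl]oxan-3-ol F1. Treating this with AgBF4 and 2,6-di-tert-butylpyridine in CH2Cl2 at −30 °C should trigger a silver-assisted Tiffeneau-type semipinacol shift, with the same anti migration of the ring bond and hence the same double inversion. The fallback returns to the route at 21, which is reduced as in step 13.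

Step 9. The β-branched copper alkoxide may capture the allyl-iridium intermediate slowly or unselectively, giving low conversion, linear ether, or weak catalyst control at the new benzylic centre. The fallback forms the other C–O bond of the ether instead. It sets out from 4, which is etherified under the same iridium catalyst with the small nucleophile Et3SiOK to give triethyl{[(1R)-1-(3,4,5-trimethoxyphenyl)prop-2-en-1-yl]oxy}silane F2, and this is desilylated with Bu4NF to (1R)-1-(3,4,5-trimethoxyphenyl)prop-2-en-1-ol F3. In parallel 14 is converted with Tf2O and 2,6-lutidine at −78 °C into (2R)-2-[(2,4,5-trimethoxyphenyl)methyl]but-3-en-1-yl trifluoromethanesulfonate F4. A Williamson etherification of F3 (NaH, THF) with F4 at −40 to 0 °C then returns to the route at 17.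

Step 7. The electron-rich benzylic bromide may self-condense before it is captured, and the doubly activated α-position may suffer γ-alkylation, double-bond migration into conjugation, or epimerisation under base. The fallback makes the same C–C bond by an aldol reaction with aldehyde 5 and needs neither steps 4 and 5 nor the bromide. It sets out from 8, which is coupled as in step 6 with commercial (S)-4-benzyl-1,3-oxazolidin-2-one (the antipode of 9, needed because the boron aldol attacks the enolate face opposite to that of the alkylation) to give (4S)-4-benzyl-3-(but-3-enoyl)-1,3-oxazolidin-2-one F5. Its dibutylboron dienolate (Bu2BOTf, iPr2NEt, CH2Cl2, −78 °C) should add 5 at the α-carbon to give the syn aldol (4S)-4-benzyl-3-[(2S,3S)-2-ethenyl-3-hydroxy-3-(2,4,5-trimethoxyphenyl)propanoyl]-1,3-oxazolidin-2-one F6. Ionic deoxygenation of the electron-rich benzylic alcohol (Et3SiH, CF3CO2H, CH2Cl2, −20 °C) would give (4S)-4-benzyl-3-{(2R)-2-[(2,4,5-trimethoxyphenyl)methyl]but-3-enoyl}-1,3-oxazolidin-2-one F7, and LiBH4 cleavage as in step 8 returns to the route at 14.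

**Further compounds**

F1 | step 12 | (2S,3S,4S,5S)-4-iodo-2-(3,4,5-trimethoxyphenyl)-5-[(2,4,5-trimethoxyphenyl)methyl]oxan-3-ol | COc1cc(OC)c(OC)cc1C[C@H]1CO[C@@H](c2cc(OC)c(OC)c(OC)c2)[C@H](O)[C@H]1I
F2 | step 9 | triethyl{[(1R)-1-(3,4,5-trimethoxyphenyl)prop-2-en-1-yl]oxy}silane | CC[Si](CC)(CC)O[C@@H](c1cc(OC)c(OC)c(OC)c1)C=C
F3 | step 9 | (1R)-1-(3,4,5-trimethoxyphenyl)prop-2-en-1-ol | O[C@@H](c1cc(OC)c(OC)c(OC)c1)C=C
F4 | step 9 | (2R)-2-[(2,4,5-trimethoxyphenyl)methyl]but-3-en-1-yl trifluoromethanesulfonate | COc1cc(OC)c(OC)cc1C[C@H](C=C)COS(=O)(=O)C(F)(F)F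
F5 | step 7 | (4S)-4-benzyl-3-(but-3-enoyl)-1,3-oxazolidin-2-one | C=CCC(=O)N1C(=O)OC[C@@H]1Cc1ccccc1
F6 | step 7 | (4S)-4-benzyl-3-[(2S,3S)-2-ethenyl-3-hydroxy-3-(2,4,5-trimethoxyphenyl)propanoyl]-1,3-oxazolidin-2-one | COc1cc(OC)c(OC)cc1[C@@H](O)[C@H](C=C)C(=O)N1C(=O)OC[C@@H]1Cc1ccccc1
F7 | step 7 | (4S)-4-benzyl-3-{(2R)-2-[(2,4,5-trimethoxyphenyl)methyl]but-3-enoyl}-1,3-oxazolidin-2-one | COc1cc(OC)c(OC)cc1C[C@H](C=C)C(=O)N1C(=O)OC[C@@H]1Cc1ccccc1
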